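Ring B is taken apart at three bonds: C4–C4a, C1–C8a and C1–O2. This is possible because C8a lies between the oxygenated C8 and C4a, and C4a carries the C4H2–C3(O2) unit. C8a and C4a therefore map onto the ipso carbon and the only free ortho carbon of 1-iodo-2,4-dimethoxybenzene, C4–C3–O2 onto a terminal epoxide, and C1 onto CO. One palladium/norbornene operation (ortho alkylation, then ipso carbonylation and lactonization) should deliver the 6,8-dimethoxy-3,4-dihydroisocoumarin with ring C attached. The precursor is a terminal epoxide on the finished, O3'-silylated ring C lactone, made from (S)-malic acid through a dichloromethyl ketone and a catalyst-controlled allylboration.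

Key step: step 7

Remarks
- Locants: isocoumarin C1–C8a (ring A benzene, ring B pyranone); C9 is the linking CH2; ring C is O1', C2'(=O), C3'(O), C4'H2, C5'.
- Structure check: ring C of the target is (3'S,5'R) with O3'–H cis to CHCl2. C3' corresponds to C2 of (S)-malic acid, and the allyl group has to add to the Re face of the C5' ketone. The C5' descriptor reads S in 7–14 and R from 15 on only because the CIP ranking of C9 and C4' changes when C3 becomes trigonal; no bond at C5' is touched. No structure needed correction.
- Assumption: the oxirane carbon is formed as both epimers. Compounds 10, 13 and 14 are carried as mixtures at that carbon (left open in their SMILES) and converge at 15.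
- Precursor design: ring C is complete and O3' is silylated before the key step, so the only alkoxide present is the one generated at C3. The epoxide is the limiting partner and the cheap iodide is in excess. A carboxylate-bearing norbornene replaces plain norbornene, and CO is metered. The C8 methyl ether is both the ortho blocking group and, later, the only ether BCl3 removes.

Step 1
Reactants: 1 (S)-malic acid
Product: 2 (S)-2-(2,2-dimethyl-5-oxo-1,3-dioxolan-4-yl)acetic acid
Conditions: 2,2-dimethoxypropane (excess), TsOH·H2O (cat.), rt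
Reagents that add atoms: 2,2-dimethoxypropane, COC(C)(C)OC
Why: Acid-catalysed transketalization in which the α-hydroxy acid unit closes the five-membered dioxolanone in preference to any larger ring, leaving only the CH2CO2H group free and the stereocentre untouched.

Step 2
Reactants: 2 (S)-2-(2,2-dimethyl-5-oxo-1,3-dioxolan-4-yl)acetic acid
Product: 4 (S)-5-(3-diazo-2-oxopropyl)-2,2-dimethyl-1,3-dioxolan-4-one, via acid chloride 3 (not isolated)
Conditions: (COCl)2, DMF (cat.), CH2Cl2, 0 °C → rt; evaporate; CH2N2 (3 equiv), Et2O, 0 °C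
Reagents that add atoms: diazomethane, C=[N+]=[N-]; oxalyl chloride, ClC(=O)C(=O)Cl (chlorine of intermediate 3 only)
Why: Acid chloride formation followed by acylation of diazomethane (first stage of the Arndt–Eistert sequence), a second equivalent of diazomethane consuming the HCl so that the acetonide and the diazoketone survive.

Step 3
Reactants: 4 (S)-5-(3-diazo-2-oxopropyl)-2,2-dimethyl-1,3-dioxolan-4-one
Product: 5 (S)-5-(3,3-dichloro-2-oxopropyl)-2,2-dimethyl-1,3-dioxolan-4-one
Conditions: PhICl2 (1.1 equiv), pyridine (5 mol %), CH2Cl2, 0 °C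
Reagents that add atoms: (dichloroiodo)benzene, ClI(Cl)c1ccccc1
Why: Halogenative dediazoniation of an α-diazoketone, in which the nucleophilic diazo carbon takes electrophilic chlorine and chloride then displaces N2, so that exactly two chlorines arrive on the terminal carbon without enolization toward C4'.

Step 4
Reactants: 5 (S)-5-(3,3-dichloro-2-oxopropyl)-2,2-dimethyl-1,3-dioxolan-4-one; 6 allylboronic acid pinacol ester
Product: 8 (3S,5S)-5-allyl-5-(dichloromethyl)-3-hydroxyoxolan-2-one, via tertiary homoallylic alcohol 7 (not isolated)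
Conditions: 6 (1.5 equiv), valine-derived aminophenol catalyst 2-[(3,5-di-tert-butyl-2-hydroxybenzyl)amino]-N,N,3-trimethylbutanamide (2.5 mol %, enantiomer chosen for Re-face delivery), NaOt-Bu (5 mol %), MeOH (2 equiv), toluene, 4 °C; then TsOH·H2O (0.2 equiv), 50 °C
Reagents that add atoms: allylboronic acid pinacol ester (6), C=CCB1OC(C)(C)C(C)(C)O1
Why: Aminophenol-catalysed enantioselective allylboration of a halomethyl ketone, in which the catalyst-bound allylboron species holds the ketone by an ammonium N–H···O=C hydrogen bond and an ammonium/C–Cl dipole attraction and transfers allyl through a six-membered chair transition state to the Re face of the C5' carbonyl (catalyst control sets C5'), after which acid-catalysed 5-exo-trig transesterification of the tertiary alcohol onto the activated dioxolanone carbonyl closes ring C with loss of acetone; since C3' is already fixed, any minor C5' epimer is a separable diastereomer.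

Step 5
Reactants: 8 (3S,5S)-5-allyl-5-(dichloromethyl)-3-hydroxyoxolan-2-one
Product: 9 (3S,5S)-5-allyl-3-(tert-butyldimethylsilyloxy)-5-(dichloromethyl)oxolan-2-one
Conditions: TBSCl (1.5 equiv), imidazole (3 equiv), DMF, rt
Reagents that add atoms: tert-butyldimethylsilyl chloride, CC(C)(C)[Si](C)(C)Cl
Why: Imidazole-mediated silylation of the only hydroxyl group, which leaves both stereocentres untouched.

Step 6
Reactants: 9 (3S,5S)-5-allyl-3-(tert-butyldimethylsilyloxy)-5-(dichloromethyl)oxolan-2-one
Product: 10 (3S,5S)-3-(tert-butyldimethylsilyloxy)-5-(dichloromethyl)-5-(oxiran-2-ylmethyl)oxolan-2-one (both oxirane epimers)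
Conditions: mCPBA (2.5 equiv), CH2Cl2, rt
Reagents that add atoms: meta-chloroperoxybenzoic acid, OOC(=O)c1cccc(Cl)c1
Why: Prilezhaev epoxidation of the only C=C bond; the new oxirane stereocentre forms unselectively, which is acceptable because this carbon becomes trigonal C3 in step 8.

Step 7
Reactants: 10 (3S,5S)-3-(tert-butyldimethylsilyloxy)-5-(dichloromethyl)-5-(oxiran-2-ylmethyl)oxolan-2-one; 11 1-iodo-2,4-dimethoxybenzene; 12 carbon monoxide
Product: 13 3-{[(3'S,5'S)-3'-(tert-butyldimethylsilyloxy)-5'-(dichloromethyl)-2'-oxooxolan-5'-yl]methyl}-6,8-dimethoxy-3,4-dihydroisocoumarin (both C3 epimers)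
Conditions: 10 (1.0 equiv), 11 (2.0 equiv), Pd(OAc)2 (10 mol %), XPhos (2-dicyclohexylphosphino-2',4',6'-triisopropylbiphenyl, 20 mol %), potassium 5-norbornene-2-carboxylate (0.5 equiv), K2CO3 (2.0 equiv), NMP, 70 °C, argon; CO (1.5 equiv) fed over 8 h by gas-tight syringe pump
Reagents that add atoms: carbon monoxide (12), [C-]#[O+]
Why: Proposed new method: oxidative addition of 11 to zerovalent palladium, exo-carbopalladation of the norbornene and carboxylate-assisted palladation of the single free ortho C–H should give a five-membered aryl–norbornyl palladacycle, which opens epoxide 10 at its CH2 terminus (oxidative addition to tetravalent palladium, then C–C reductive elimination, forming C4–C4a); the aryl group, now flanked by two ortho substituents, expels the norbornene by β-carbon elimination, and the hindered divalent aryl–palladium inserts CO (C1–C8a) before the tethered C3 alkoxide attacks the acyl carbon (C1–O2) and releases zerovalent palladium. The closest known reaction types are Catellani ortho-alkylations of aryl iodides with epoxides that end in a ring closure (Heck/oxa-Michael or ipso C–O coupling) and palladium-catalysed carbonylative lactonization of 2-(2-hydroxyalkyl)aryl halides; merging them in one catalytic cycle is the untested part. Ring B closes by 6-exo-trig attack of the alkoxide on the acyl–palladium carbon. No stereocentre is created, since C3 keeps the configuration of the oxirane carbon (only the CH2–O bond breaks) and C3' and C5' are spectators. The step needs ortho alkylation before ipso carbonylation and epoxide opening at the unsubstituted carbon: the C8 methoxy group blocks the second ortho position and forces norbornene extrusion after one alkylation, sterics direct the opening to CH2, and a low stationary CO concentration with excess 11 and mediator keeps CO from intercepting the first aryl–palladium species or the palladacycle.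

Step 8
Reactants: 13 3-{[(3'S,5'S)-3'-(tert-butyldimethylsilyloxy)-5'-(dichloromethyl)-2'-oxooxolan-5'-yl]methyl}-6,8-dimethoxy-3,4-dihydroisocoumarin
Product: 15 O3'-TBS 6,8-dimethoxyisocoumarin [3-{[(3'S,5'R)-3'-(tert-butyldimethylsilyloxy)-5'-(dichloromethyl)-2'-oxooxolan-5'-yl]methyl}-6,8-dimethoxyisochromen-1-one], via C4 bromide 14 (not isolated)
Conditions: NBS (1.1 equiv), AIBN (azobisisobutyronitrile, 10 mol %), PhCF3, 80 °C, lamp; then Et3N (3 equiv), rt
Reagents that add atoms: N-bromosuccinimide, O=C1CCC(=O)N1Br (bromine of intermediate 14 only)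
Why: Wohl–Ziegler bromination at the benzylic C4–H (the weakest C–H bond, radical chain in a non-polar medium) followed by amine-promoted E2 loss of HBr across C3–C4, driven by conjugation of the new isocoumarin; both C3 epimers converge on one product.

Step 9
Reactants: 15 O3'-TBS 6,8-dimethoxyisocoumarin
Product: 17 8-hydroxy-6-methoxy-3-{[(3'S,5'R)-5'-(dichloromethyl)-3'-hydroxy-2'-oxooxolan-5'-yl]methyl}isochromen-1-one (target), via C8 phenol silyl ether 16 (not isolated)
Conditions: BCl3 (3 equiv), CH2Cl2, −78 → 0 °C; H2O quench, extract, concentrate; HF·pyridine, THF, 0 °C → rt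
Reagents that add atoms: none
Why: Chelation-controlled Lewis-acid ether cleavage, in which BCl3 bridges the C1 carbonyl and the peri C8 methoxy oxygen so that chloride removes only that methyl group and spares the C6 ether, followed by fluoride-driven desilylation of O3' that neither lactone should notice; any silyl loss in the first stage is harmless.

Compound list
1 | (S)-malic acid | OC(=O)C[C@H](O)C(=O)O | starting material
2 | (S)-2-(2,2-dimethyl-5-oxo-1,3-dioxolan-4-yl)acetic acid | CC1(C)O[C@@H](CC(=O)O)C(=O)O1 | intermediate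
3 | (S)-2-(2,2-dimethyl-5-oxo-1,3-dioxolan-4-yl)acetyl chloride | CC1(C)O[C@@H](CC(=O)Cl)C(=O)O1 | intermediate
4 | (S)-5-(3-diazo-2-oxopropyl)-2,2-dimethyl-1,3-dioxolan-4-one | CC1(C)O[C@@H](CC(=O)C=[N+]=[N-])C(=O)O1 | intermediate
5 | (S)-5-(3,3-dichloro-2-oxopropyl)-2,2-dimethyl-1,3-dioxolan-4-one | CC1(C)O[C@@H](CC(=O)C(Cl)Cl)C(=O)O1 | intermediate
6 | allylboronic acid pinacol ester | C=CCB1OC(C)(C)C(C)(C)O1 | starting material
7 | (S)-5-[(S)-2-(dichloromethyl)-2-hydroxypent-4-en-1-yl]-2,2-dimethyl-1,3-dioxolan-4-one | CC1(C)O[C@@H](C[C@@](O)(CC=C)C(Cl)Cl)C(=O)O1 | intermediate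
8 | (3S,5S)-5-allyl-5-(dichloromethyl)-3-hydroxyoxolan-2-one (OH cis to CHCl2) | C=CC[C@@]1(C(Cl)Cl)C[C@H](O)C(=O)O1 | intermediate
9 | (3S,5S)-5-allyl-3-(tert-butyldimethylsilyloxy)-5-(dichloromethyl)oxolan-2-one | C=CC[C@@]1(C(Cl)Cl)C[C@H](O[Si](C)(C)C(C)(C)C)C(=O)O1 | intermediate
10 | (3S,5S)-3-(tert-butyldimethylsilyloxy)-5-(dichloromethyl)-5-(oxiran-2-ylmethyl)oxolan-2-one, both oxirane epimers | C1OC1C[C@@]2(C(Cl)Cl)C[C@H](O[Si](C)(C)C(C)(C)C)C(=O)O2 | intermediate
11 | 1-iodo-2,4-dimethoxybenzene | COc1ccc(I)c(OC)c1 | starting material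
12 | carbon monoxide | [C-]#[O+] | starting material
13 | 3-{[(3'S,5'S)-3'-(tert-butyldimethylsilyloxy)-5'-(dichloromethyl)-2'-oxooxolan-5'-yl]methyl}-6,8-dimethoxy-3,4-dihydroisocoumarin, both C3 epimers | COc1cc(OC)c2C(=O)OC(Cc2c1)C[C@@]3(C(Cl)Cl)C[C@H](O[Si](C)(C)C(C)(C)C)C(=O)O3 | intermediate
14 | 4-bromo derivative of 13, mixture at C3 and C4 | COc1cc(OC)c2C(=O)OC(C(Br)c2c1)C[C@@]3(C(Cl)Cl)C[C@H](O[Si](C)(C)C(C)(C)C)C(=O)O3 | intermediate
15 | 3-{[(3'S,5'R)-3'-(tert-butyldimethylsilyloxy)-5'-(dichloromethyl)-2'-oxooxolan-5'-yl]methyl}-6,8-dimethoxyisochromen-1-one | COc1cc(OC)c2c(=O)oc(C[C@@]3(C(Cl)Cl)C[C@H](O[Si](C)(C)C(C)(C)C)C(=O)O3)cc2c1 | intermediate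
16 | 3-{[(3'S,5'R)-3'-(tert-butyldimethylsilyloxy)-5'-(dichloromethyl)-2'-oxooxolan-5'-yl]methyl}-8-hydroxy-6-methoxyisochromen-1-one | COc1cc(O)c2c(=O)oc(C[C@@]3(C(Cl)Cl)C[C@H](O[Si](C)(C)C(C)(C)C)C(=O)O3)cc2c1 | intermediate
17 | 3-{[(3'S,5'R)-5'-(dichloromethyl)-3'-hydroxy-2'-oxooxolan-5'-yl]methyl}-8-hydroxy-6-methoxyisochromen-1-one | COc1cc(O)c2c(=O)oc(C[C@@]3(C(Cl)Cl)C[C@H](O)C(=O)O3)cc2c1 | target

Total step count: 9. Longest linear sequence: 9 steps (1 → 17); compounds 6, 11 and 12 are bought and enter directly.

Steps most likely to fail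

1. Step 7 (the one new method). CO may insert into the first aryl–palladium species before the norbornene does, or into the palladacycle. If CO is too scarce, the C3 alkoxide may instead couple at the ipso carbon and give a dihydrobenzofuran; if it is too abundant, it may sequester zerovalent palladium. The fallback uses known chemistry, sets out from 10 and returns at 13. Commercial (3,5-dimethoxyphenyl)magnesium chloride with catalytic CuI in THF at −40 °C opens the oxirane of 10 at its CH2 terminus and should give the secondary alcohol 1-(3,5-dimethoxyphenyl)-3-(ring C)propan-2-ol F1. N-Iodosuccinimide in MeCN then iodinates the ring carbon flanked by the side chain and a methoxy group (para to the other methoxy), giving the aryl iodide F2. A conventional carbonylative lactonization of this 2-(2-hydroxyalkyl)aryl iodide (Pd(OAc)2, 1,1'-bis(diphenylphosphino)ferrocene, CO 1 atm, K2CO3, DMF, 80 °C) closes ring B to 13.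

2. Step 4. Facial selectivity at C5' may erode through uncatalysed background allylboration of the activated ketone or a mismatch with C3', and the alkoxide co-catalyst may trigger β-elimination of the dioxolanone oxygen from the enolizable ketone. The fallback sets out from 5 and returns at 8. A base-free Hosomi–Sakurai allylation (allyltrimethylsilane, TiCl4, CH2Cl2, −78 °C) gives alcohol 7 together with its carbinol epimer, the (R)-configured tertiary alcohol F3. The same TsOH lactonization converts both, and 8 is separated by chromatography from its C5' epimer, the trans lactone F4, which is discarded; the cis/trans assignment rests on NOE between H3' and the C5' substituents.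

3. Step 8. Ionic bromination of the electron-rich dimethoxyarene at C5 or C7 may outrun the radical chain at C4. The fallback sets out from 13 and returns at 16 by making the ring less electron-rich before the bromination.
   - BCl3 (CH2Cl2, −78 °C) cleaves the chelated C8 methyl ether to give the 8-hydroxy-6-methoxy-3,4-dihydroisocoumarin silyl ether F5.
   - Ac2O/pyridine gives the 8-acetoxy compound F6.
   - NBS/AIBN in PhCF3 gives the 8-acetoxy C4 bromide F7, which Et3N converts to the 8-acetoxy-6-methoxyisocoumarin silyl ether F8.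
   - NH4OAc in aqueous MeOH removes the aryl acetate to give 16, which is desilylated with HF·pyridine as in the second stage of step 9.

Further compounds
F1 | step 7 | (3S,5S)-3-(tert-butyldimethylsilyloxy)-5-(dichloromethyl)-5-[3-(3,5-dimethoxyphenyl)-2-hydroxypropyl]oxolan-2-one, both carbinol epimers | COc1cc(OC)cc(CC(O)C[C@@]2(C(Cl)Cl)C[C@H](O[Si](C)(C)C(C)(C)C)C(=O)O2)c1
F2 | step 7 | (3S,5S)-3-(tert-butyldimethylsilyloxy)-5-(dichloromethyl)-5-[2-hydroxy-3-(2-iodo-3,5-dimethoxyphenyl)propyl]oxolan-2-one, both carbinol epimers | COc1cc(OC)c(I)c(CC(O)C[C@@]2(C(Cl)Cl)C[C@H](O[Si](C)(C)C(C)(C)C)C(=O)O2)c1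
F3 | step 4 | (S)-5-[(R)-2-(dichloromethyl)-2-hydroxypent-4-en-1-yl]-2,2-dimethyl-1,3-dioxolan-4-one | CC1(C)O[C@@H](C[C@](O)(CC=C)C(Cl)Cl)C(=O)O1
F4 | step 4 | (3S,5R)-5-allyl-5-(dichloromethyl)-3-hydroxyoxolan-2-one | C=CC[C@]1(C(Cl)Cl)C[C@H](O)C(=O)O1
F5 | step 8 | 3-{[(3'S,5'S)-3'-(tert-butyldimethylsilyloxy)-5'-(dichloromethyl)-2'-oxooxolan-5'-yl]methyl}-8-hydroxy-6-methoxy-3,4-dihydroisocoumarin, both C3 epimers | COc1cc(O)c2C(=O)OC(Cc2c1)C[C@@]3(C(Cl)Cl)C[C@H](O[Si](C)(C)C(C)(C)C)C(=O)O3
F6 | step 8 | 8-acetoxy analogue of F5 | COc1cc(OC(C)=O)c2C(=O)OC(Cc2c1)C[C@@]3(C(Cl)Cl)C[C@H](O[Si](C)(C)C(C)(C)C)C(=O)O3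
F7 | step 8 | 4-bromo derivative of F6, mixture at C3 and C4 | COc1cc(OC(C)=O)c2C(=O)OC(C(Br)c2c1)C[C@@]3(C(Cl)Cl)C[C@H](O[Si](C)(C)C(C)(C)C)C(=O)O3
F8 | step 8 | 8-acetoxy-3-{[(3'S,5'R)-3'-(tert-butyldimethylsilyloxy)-5'-(dichloromethyl)-2'-oxooxolan-5'-yl]methyl}-6-methoxyisochromen-1-one | COc1cc(OC(C)=O)c2c(=O)oc(C[C@@]3(C(Cl)Cl)C[C@H](O[Si](C)(C)C(C)(C)C)C(=O)O3)cc2c1
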